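**Plan**

- Retrosynthetic cuts, in order: the E alkene Cα=Cβ (back to a benzylic alcohol, then an aryl ketone); the pyranone of coumarin A at O1–C2 and C4–C4a (phenol plus propiolic acid); C8–Cα and C8a–O1 together (aryne plus carboxylic acid); the acid carbon (one-carbon homologation of a formyl group); finally C1–C2 and C5–C6 of the cyclohexene (Diels–Alder).
- Enabling feature: in coumarin A, C8 sits between ring oxygen O1 on C8a and the methoxy-bearing C7, with the C5 methoxy para to it, and carries the two-carbon bridge Cα–Cβ to quaternary ring carbon C1. A 3-methoxyaryne inserting into the C–O bond of a carboxylic acid lays down exactly this oxygen/acyl/methoxy sequence on adjacent carbons.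
- Forward order: coumarin B is present from the start and is extended to a 1-aryl-3-methylbutadiene; the cyclohexene ring arises first by cycloaddition with methacrolein; the side chain is lengthened to the acetic acid; the second arene is joined by the aryne acyl transfer; the coumarin A pyranone is closed; the alkene is made last.
- Stereochemistry: both stereocentres (quaternary C1, tertiary C2) come from one catalyst-controlled endo Diels–Alder reaction and are not touched afterwards; the E alkene comes from a syn-elimination.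

Key step: step 11

Assumption: the sense of induction in step 4 is taken from the usual formyl C–H···O pre-transition-state model of cationic oxazaborolidines, which for the (S)-catalyst leaves the Re face of the methacrolein α-carbon open; should the antipodal cycloadduct form, the (R)-catalyst would be used with nothing else changed.

**Route**

Step 1
Reactants: 1 5,7-dimethoxy-2H-chromen-2-one
Product: 2 8-iodo-5,7-dimethoxy-2H-chromen-2-one
Conditions: NIS, TFA (0.3 equiv), MeCN, 0 → 23 °C
Reagents that add atoms: N-iodosuccinimide, O=C1CCC(=O)N1I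
Why: Electrophilic aromatic iodination with acid-activated NIS should go to C8, which is ortho to the C7 methoxy group and the ring oxygen, para to the C5 methoxy group and less crowded than C6 between two methoxy groups, while the pyranone C3 is far less nucleophilic.

Step 2
Reactants: 2 8-iodo-5,7-dimethoxy-2H-chromen-2-one; 3 2-methylbut-3-en-2-ol
Product: 4 8-[(1E)-3-hydroxy-3-methylbut-1-en-1-yl]-5,7-dimethoxy-2H-chromen-2-one
Conditions: Pd(OAc)2 (5 mol %), P(o-tol)3 (10 mol %), Et3N, DMF, 90 °C
Reagents that add atoms: none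
Why: Mizoroki–Heck coupling, in which the arylpalladium species adds to the unsubstituted alkene terminus and β-hydride elimination is possible only from the benzylic CH2 because the carbinol carbon is quaternary, so the (E)-styryl tertiary alcohol is the single expected product.

Step 3
Reactants: 4 8-[(1E)-3-hydroxy-3-methylbut-1-en-1-yl]-5,7-dimethoxy-2H-chromen-2-one
Product: 5 5,7-dimethoxy-8-[(1E)-3-methylbuta-1,3-dien-1-yl]-2H-chromen-2-one
Conditions: MsCl, Et3N, CH2Cl2, 0 → 23 °C; used at once
Reagents that add atoms: none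
Why: Dehydration of the tertiary allylic alcohol through its mesylate, with elimination toward a methyl group (the only β-hydrogens), should give the conjugated diene without touching the E alkene; the diene is not stored because 1-aryl-3-methylbutadienes dimerise on standing.

Step 4
Reactants: 5 5,7-dimethoxy-8-[(1E)-3-methylbuta-1,3-dien-1-yl]-2H-chromen-2-one; 6 methacrolein (2-methylprop-2-enal)
Product: 7 (1S,2S)-2-(5,7-dimethoxy-2-oxo-2H-chromen-8-yl)-1,4-dimethylcyclohex-3-ene-1-carbaldehyde (formyl cis to the coumarinyl group)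
Conditions: (S)-3,3-diphenyl-1-(2-methylphenyl)tetrahydro-1H,3H-pyrrolo[1,2-c][1,3,2]oxazaborole (20 mol %), Tf2NH (18 mol %), 6 (5 equiv), CH2Cl2, −78 °C
Reagents that add atoms: none
Why: Enantioselective Diels–Alder reaction under a chiral cationic oxazaborolidine, in which the diene terminus remote from the aryl group (largest HOMO coefficient, reinforced by the 3-methyl group) bonds to the β-carbon of boron-bound methacrolein so that the quaternary C1 forms next to the aryl-bearing C2, the formyl group takes the endo position and so ends cis to the coumarinyl group, and the catalyst, which holds the s-trans enal by B–O coordination and a formyl C–H···O contact with one face covered by a phenyl group, leaves the Re face of the α-carbon open, setting (1S,2S) in one event.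

Step 5
Reactants: 7 (1S,2S)-2-(5,7-dimethoxy-2-oxo-2H-chromen-8-yl)-1,4-dimethylcyclohex-3-ene-1-carbaldehyde; 8 (methoxymethyl)triphenylphosphonium chloride
Product: 9 8-[(1R,6S)-6-(2-methoxyethenyl)-3,6-dimethylcyclohex-2-en-1-yl]-5,7-dimethoxy-2H-chromen-2-one (E/Z mixture at the enol ether)
Conditions: 8, KN(SiMe3)2, THF, 0 °C; then 7, 0 → 23 °C
Reagents that add atoms: none
Why: Wittig methoxymethylenation of a non-enolisable aldehyde that is far more electrophilic than the lactone carbonyl; the ylide is preformed with a non-nucleophilic amide base so that no alkoxide is present to open the coumarin, and the enol ether geometry is of no consequence.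

Step 6
Reactants: 9 8-[(1R,6S)-6-(2-methoxyethenyl)-3,6-dimethylcyclohex-2-en-1-yl]-5,7-dimethoxy-2H-chromen-2-one
Product: 10 2-[(1R,2R)-2-(5,7-dimethoxy-2-oxo-2H-chromen-8-yl)-1,4-dimethylcyclohex-3-en-1-yl]acetaldehyde
Conditions: 2 M HCl (aq), THF, 23 °C
Reagents that add atoms: water, O
Why: Acid-catalysed enol ether hydrolysis through the oxocarbenium ion and hemiacetal, where the water-rich medium should trap the cation before the ring alkene can and neither stereocentre is epimerisable.

Step 7
Reactants: 10 2-[(1R,2R)-2-(5,7-dimethoxy-2-oxo-2H-chromen-8-yl)-1,4-dimethylcyclohex-3-en-1-yl]acetaldehyde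
Product: 11 2-[(1R,2R)-2-(5,7-dimethoxy-2-oxo-2H-chromen-8-yl)-1,4-dimethylcyclohex-3-en-1-yl]acetic acid
Conditions: NaClO2, NaH2PO4, 2-methylbut-2-ene, t-BuOH/H2O, 0 → 23 °C
Reagents that add atoms: sodium chlorite, [Na+].[O-]Cl=O
Why: Pinnick oxidation converts the aldehyde to the acid under buffered conditions, with 2-methylbut-2-ene consuming the hypochlorous acid that would otherwise chlorinate the alkene or the dimethoxyarene.

Step 8
Reactants: 12 3,5-dimethoxyphenol; 13 isopropyl isocyanate
Product: 14 3,5-dimethoxyphenyl N-(propan-2-yl)carbamate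
Conditions: Et3N (10 mol %), CH2Cl2, 23 °C
Reagents that add atoms: none
Why: Amine-catalysed addition of the phenol to the isocyanate gives the N-monosubstituted O-aryl carbamate, a strong ortho-directing group that can later be removed under mild base.

Step 9
Reactants: 14 3,5-dimethoxyphenyl N-(propan-2-yl)carbamate
Product: 17 3,5-dimethoxy-2-(trimethylsilyl)phenyl N-(propan-2-yl)carbamate, via N-silyl carbamate 15 (not isolated), via doubly silylated carbamate 16 (not isolated)
Conditions: TMSOTf, TMEDA, Et2O, 0 → 23 °C; n-BuLi, TMEDA, −78 °C; TMSCl, −78 → 23 °C; aq NH4Cl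
Reagents that add atoms: chlorotrimethylsilane, C[Si](C)(C)Cl
Why: Directed ortho-metalation, in which transient N-silylation masks the N–H, n-BuLi/TMEDA lithiates the position flanked by the carbamate oxygen and a methoxy group (both direct there and the two such positions are equivalent by symmetry), TMSCl traps the aryllithium and the labile N–Si bond is hydrolysed on work-up.

Step 10
Reactants: 17 3,5-dimethoxy-2-(trimethylsilyl)phenyl N-(propan-2-yl)carbamate
Product: 19 3,5-dimethoxy-2-(trimethylsilyl)phenyl trifluoromethanesulfonate, via silyl phenol 18 (not isolated)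
Conditions: DBU, Et2NH, MeCN, 40 °C; then PhNTf2, 23 °C
Reagents that add atoms: N-phenylbis(trifluoromethanesulfonimide), O=S(=O)(N(c1ccccc1)S(=O)(=O)C(F)(F)F)C(F)(F)F
Why: Base-induced E1cB cleavage of the N–H carbamate releases the phenoxide and isopropyl isocyanate (scavenged by Et2NH as a urea), and the phenoxide is triflated in the same flask; the wholly basic medium avoids protodesilylation of the electron-rich arylsilane.

Step 11
Reactants: 11 2-[(1R,2R)-2-(5,7-dimethoxy-2-oxo-2H-chromen-8-yl)-1,4-dimethylcyclohex-3-en-1-yl]acetic acid; 19 3,5-dimethoxy-2-(trimethylsilyl)phenyl trifluoromethanesulfonate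
Product: 21 8-{(1R,6R)-6-[2-(2-hydroxy-4,6-dimethoxyphenyl)-2-oxoethyl]-3,6-dimethylcyclohex-2-en-1-yl}-5,7-dimethoxy-2H-chromen-2-one, via 3,5-dimethoxybenzyne 20 (not isolated)
Conditions: 19 (1.5 equiv), CsF (4 equiv), THF, 125 °C, sealed tube
Reagents that add atoms: none
Why: Fluoride converts 11 into its caesium carboxylate and strips the silyl group from 19 with loss of triflate to give aryne 20; the carboxylate oxygen adds to the aryne carbon remote from the flanking methoxy group, the resulting aryl anion attacks the ester carbonyl through a four-membered alkoxide, and this opens to the ortho-acyl phenoxide, so the aryne is formally inserted into the acyl C–O bond and the C–O and C–C bonds of the future C8a and C8 form in one operation. The closest known reaction type is the insertion of arynes into the C–O bond of carboxylic acids to give ortho-hydroxyaryl ketones, a relative of the acyl-alkylation of arynes with β-keto esters. No ring is closed, since the four-membered intermediate is not kept, and no stereocentre is formed; the quaternary C1 and the non-acidic C2 are not at risk under fluoride. The step needs regioselective addition to an unsymmetrical aryne, and the methoxy group beside the triple bond secures it by inductively stabilising negative charge on the adjacent carbon, which places the acyl carbon between OH and OCH3 with the second OCH3 para. It also needs the acyl shift to outrun protonation of the aryl anion, which the aprotic medium, the excess of CsF and the high temperature favour, and the carboxylate is the only strong nucleophile present.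

Step 12
Reactants: 21 8-{(1R,6R)-6-[2-(2-hydroxy-4,6-dimethoxyphenyl)-2-oxoethyl]-3,6-dimethylcyclohex-2-en-1-yl}-5,7-dimethoxy-2H-chromen-2-one; 22 propiolic acid
Product: 23 2-{2-[(1R,2R)-2-(5,7-dimethoxy-2-oxo-2H-chromen-8-yl)-1,4-dimethylcyclohex-3-en-1-yl]acetyl}-3,5-dimethoxyphenyl prop-2-ynoate
Conditions: DCC, DMAP (5 mol %), CH2Cl2, 0 °C
Reagents that add atoms: none
Why: Carbodiimide (Steglich) esterification of the only hydroxyl group in the molecule, with low temperature and little DMAP to limit conjugate addition of the phenol to the propiolate.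

Step 13
Reactants: 23 2-{2-[(1R,2R)-2-(5,7-dimethoxy-2-oxo-2H-chromen-8-yl)-1,4-dimethylcyclohex-3-en-1-yl]acetyl}-3,5-dimethoxyphenyl prop-2-ynoate
Product: 24 8-{2-[(1R,2R)-2-(5,7-dimethoxy-2-oxo-2H-chromen-8-yl)-1,4-dimethylcyclohex-3-en-1-yl]acetyl}-5,7-dimethoxy-2H-chromen-2-one
Conditions: Ph3PAuCl (5 mol %), AgOTf (5 mol %), 1,2-dichloroethane, 23 °C
Reagents that add atoms: none
Why: Intramolecular alkyne hydroarylation catalysed by cationic monovalent gold, in which the π-activated alkyne is attacked in a 6-endo-dig manner by the only free ortho carbon (activated ortho and para by the two methoxy groups) and protodeauration gives the coumarin A pyranone, while the ketone and the remote ring alkene stay untouched.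

Step 14
Reactants: 24 8-{2-[(1R,2R)-2-(5,7-dimethoxy-2-oxo-2H-chromen-8-yl)-1,4-dimethylcyclohex-3-en-1-yl]acetyl}-5,7-dimethoxy-2H-chromen-2-one
Product: 25 8-{2-[(1R,2R)-2-(5,7-dimethoxy-2-oxo-2H-chromen-8-yl)-1,4-dimethylcyclohex-3-en-1-yl]-1-hydroxyethyl}-5,7-dimethoxy-2H-chromen-2-one (both carbinol epimers)
Conditions: NaBH4, CeCl3·7H2O, MeOH/THF, 0 → 23 °C
Reagents that add atoms: none
Why: Luche reduction, in which CeCl3 activates the hindered aryl ketone toward NaBH4 and disfavours conjugate reduction of the two coumarin lactones; the new carbinol centre forms without control, which is immaterial because it is removed in the next step.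

Step 15
Reactants: 25 8-{2-[(1R,2R)-2-(5,7-dimethoxy-2-oxo-2H-chromen-8-yl)-1,4-dimethylcyclohex-3-en-1-yl]-1-hydroxyethyl}-5,7-dimethoxy-2H-chromen-2-one
Product: 26 8-{(E)-2-[(1R,2R)-2-(5,7-dimethoxy-2-oxo-2H-chromen-8-yl)-1,4-dimethylcyclohex-3-en-1-yl]ethenyl}-5,7-dimethoxy-2H-chromen-2-one (CNP0164660.2)
Conditions: Burgess reagent (methyl N-(triethylammoniosulfonyl)carbamate), toluene, 70 °C
Reagents that add atoms: none
Why: Burgess dehydration, in which the sulfamate ester undergoes thermal syn-elimination with one of the adjacent CH2 hydrogens (the only β-hydrogens) and the E alkene should form because the Z isomer would press the 2,6-disubstituted aryl ring against the quaternary carbon, while the neutral conditions keep the benzylic position from ionising toward the ring alkene.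

**Compound list**

1 | 5,7-dimethoxy-2H-chromen-2-one | COc1cc(OC)c2ccc(=O)oc2c1 | starting material
2 | 8-iodo-5,7-dimethoxy-2H-chromen-2-one | COc1cc(OC)c2ccc(=O)oc2c1I | intermediate
3 | 2-methylbut-3-en-2-ol | C=CC(C)(C)O | starting material
4 | 8-[(1E)-3-hydroxy-3-methylbut-1-en-1-yl]-5,7-dimethoxy-2H-chromen-2-one | COc1cc(OC)c2ccc(=O)oc2c1/C=C/C(C)(C)O | intermediate
5 | 5,7-dimethoxy-8-[(1E)-3-methylbuta-1,3-dien-1-yl]-2H-chromen-2-one | COc1cc(OC)c2ccc(=O)oc2c1/C=C/C(C)=C | intermediate
6 | methacrolein | C=C(C)C=O | starting material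
7 | (1S,2S)-2-(5,7-dimethoxy-2-oxo-2H-chromen-8-yl)-1,4-dimethylcyclohex-3-ene-1-carbaldehyde | O=C[C@@]1(C)CCC(C)=C[C@H]1c1c(OC)cc(OC)c2ccc(=O)oc12 | intermediate
8 | (methoxymethyl)triphenylphosphonium chloride | COC[P+](c1ccccc1)(c1ccccc1)c1ccccc1.[Cl-] | starting material
9 | 8-[(1R,6S)-6-(2-methoxyethenyl)-3,6-dimethylcyclohex-2-en-1-yl]-5,7-dimethoxy-2H-chromen-2-one (E/Z mixture) | COC=C[C@@]1(C)CCC(C)=C[C@H]1c1c(OC)cc(OC)c2ccc(=O)oc12 | intermediate
10 | 2-[(1R,2R)-2-(5,7-dimethoxy-2-oxo-2H-chromen-8-yl)-1,4-dimethylcyclohex-3-en-1-yl]acetaldehyde | O=CC[C@@]1(C)CCC(C)=C[C@H]1c1c(OC)cc(OC)c2ccc(=O)oc12 | intermediate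
11 | 2-[(1R,2R)-2-(5,7-dimethoxy-2-oxo-2H-chromen-8-yl)-1,4-dimethylcyclohex-3-en-1-yl]acetic acid | OC(=O)C[C@@]1(C)CCC(C)=C[C@H]1c1c(OC)cc(OC)c2ccc(=O)oc12 | intermediate
12 | 3,5-dimethoxyphenol | COc1cc(O)cc(OC)c1 | starting material
13 | isopropyl isocyanate | CC(C)N=C=O | starting material
14 | 3,5-dimethoxyphenyl N-(propan-2-yl)carbamate | COc1cc(OC)cc(OC(=O)NC(C)C)c1 | intermediate
15 | 3,5-dimethoxyphenyl N-(propan-2-yl)-N-(trimethylsilyl)carbamate | COc1cc(OC)cc(OC(=O)N(C(C)C)[Si](C)(C)C)c1 | intermediate, not isolated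
16 | 3,5-dimethoxy-2-(trimethylsilyl)phenyl N-(propan-2-yl)-N-(trimethylsilyl)carbamate | COc1cc(OC)c([Si](C)(C)C)c(OC(=O)N(C(C)C)[Si](C)(C)C)c1 | intermediate, not isolated
17 | 3,5-dimethoxy-2-(trimethylsilyl)phenyl N-(propan-2-yl)carbamate | COc1cc(OC)c([Si](C)(C)C)c(OC(=O)NC(C)C)c1 | intermediate
18 | 3,5-dimethoxy-2-(trimethylsilyl)phenol | COc1cc(OC)c([Si](C)(C)C)c(O)c1 | intermediate, not isolated
19 | 3,5-dimethoxy-2-(trimethylsilyl)phenyl trifluoromethanesulfonate | COc1cc(OC)c([Si](C)(C)C)c(OS(=O)(=O)C(F)(F)F)c1 | intermediate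
20 | 3,5-dimethoxybenzyne (1,2-didehydro-3,5-dimethoxybenzene) | COC1=CC(OC)=CC#C1 | intermediate, not isolated
21 | 8-{(1R,6R)-6-[2-(2-hydroxy-4,6-dimethoxyphenyl)-2-oxoethyl]-3,6-dimethylcyclohex-2-en-1-yl}-5,7-dimethoxy-2H-chromen-2-one | O=C(C[C@@]1(C)CCC(C)=C[C@H]1c1c(OC)cc(OC)c2ccc(=O)oc12)c1c(O)cc(OC)cc1OC | intermediate
22 | propiolic acid | OC(=O)C#C | starting material
23 | 2-{2-[(1R,2R)-2-(5,7-dimethoxy-2-oxo-2H-chromen-8-yl)-1,4-dimethylcyclohex-3-en-1-yl]acetyl}-3,5-dimethoxyphenyl prop-2-ynoate | C#CC(=O)Oc1cc(OC)cc(OC)c1C(=O)C[C@@]1(C)CCC(C)=C[C@H]1c1c(OC)cc(OC)c2ccc(=O)oc12 | intermediate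
24 | 8-{2-[(1R,2R)-2-(5,7-dimethoxy-2-oxo-2H-chromen-8-yl)-1,4-dimethylcyclohex-3-en-1-yl]acetyl}-5,7-dimethoxy-2H-chromen-2-one | COc1cc(OC)c2ccc(=O)oc2c1C(=O)C[C@@]1(C)CCC(C)=C[C@H]1c1c(OC)cc(OC)c2ccc(=O)oc12 | intermediate
25 | 8-{2-[(1R,2R)-2-(5,7-dimethoxy-2-oxo-2H-chromen-8-yl)-1,4-dimethylcyclohex-3-en-1-yl]-1-hydroxyethyl}-5,7-dimethoxy-2H-chromen-2-one (both carbinol epimers) | COc1cc(OC)c2ccc(=O)oc2c1C(O)C[C@@]1(C)CCC(C)=C[C@H]1c1c(OC)cc(OC)c2ccc(=O)oc12 | intermediate
26 | 8-{(E)-2-[(1R,2R)-2-(5,7-dimethoxy-2-oxo-2H-chromen-8-yl)-1,4-dimethylcyclohex-3-en-1-yl]ethenyl}-5,7-dimethoxy-2H-chromen-2-one (CNP0164660.2) | COc1cc(OC)c2ccc(=O)oc2c1/C=C/[C@@]1(C)CCC(C)=C[C@H]1c1c(OC)cc(OC)c2ccc(=O)oc12 | target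

**Count**

Total steps: 15. Longest linear sequence: 12 steps (steps 1–7 and 11–15); the aryne precursor branch (steps 8–10) joins at step 11.

**Steps most likely to fail**

1. Step 11 (aryne acyl transfer). The aryl anion formed after O-arylation may be protonated before the acyl shift, leaving only the aryl ester, or the product phenoxide may be arylated by a second aryne. The fallback sets out from aldehyde 10 and comes back at 21, making the same ketone by carbonyl addition instead of aryne insertion. Phenol 12 would be protected (MOMCl, i-Pr2NEt, CH2Cl2) as 1,3-dimethoxy-5-(methoxymethoxy)benzene F1. Lithiation between the MOM ether and a methoxy group (n-BuLi, THF, 0 °C), transmetalation with anhydrous CeCl3 and addition to 10 at −78 °C, where the aldehyde should react well before the lactone, would give the benzylic alcohol 8-[(1R,6R)-6-{2-[2,4-dimethoxy-6-(methoxymethoxy)phenyl]-2-hydroxyethyl}-3,6-dimethylcyclohex-2-en-1-yl]-5,7-dimethoxy-2H-chromen-2-one F2 as a mixture of carbinol epimers. Dess–Martin periodinane would oxidise it to the MOM-protected ketone 8-[(1R,6R)-6-{2-[2,4-dimethoxy-6-(methoxymethoxy)phenyl]-2-oxoethyl}-3,6-dimethylcyclohex-2-en-1-yl]-5,7-dimethoxy-2H-chromen-2-one F3, and HCl in MeOH at 23 °C would remove the MOM group to give 21.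

2. Step 4 (enantioselective Diels–Alder). Face or endo/exo discrimination may be insufficient with this hindered diene, the lactone carbonyl may tie up the Lewis acid, or the diene may oligomerise under acid. The fallback sets out from 1 and comes back at 7, setting C2 by allylic substitution and C1 by substrate-controlled alkylation.
   - Rieche formylation of 1 (Cl2CHOMe, TiCl4, CH2Cl2, 0 °C) would give 5,7-dimethoxy-2-oxo-2H-chromene-8-carbaldehyde F4, and vinylmagnesium bromide (THF, −78 °C) would give racemic 8-(1-hydroxyprop-2-en-1-yl)-5,7-dimethoxy-2H-chromen-2-one F5.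
   - The aldehyde partner would come from lithiated acetaldehyde N-cyclohexylimine and 4-bromo-2-methylbut-1-ene, which give N-cyclohexyl-5-methylhex-5-en-1-imine F6, hydrolysed with aqueous oxalic acid to 5-methylhex-5-enal F7.
   - Iridium/enamine allylation of F7 with F5 ([Ir(cod)Cl]2, the antipode of a phosphoramidite–alkene ligand that gives the 3R centre, a diarylprolinol silyl ether, an acid promoter, 1,2-dichloroethane, 25 °C) would give (3R)-3-(5,7-dimethoxy-2-oxo-2H-chromen-8-yl)-2-(3-methylbut-3-en-1-yl)pent-4-enal F8; its C2 configuration does not matter.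
   - Ring-closing metathesis with the second-generation Grubbs catalyst (CH2Cl2, 40 °C) would give (2R)-2-(5,7-dimethoxy-2-oxo-2H-chromen-8-yl)-4-methylcyclohex-3-ene-1-carbaldehyde F9.
   - Methylation of its potassium enolate (KN(SiMe3)2, MeI, THF, −78 °C) on the face away from the neighbouring aryl group would place the methyl group trans to the aryl group and give 7.

3. Step 15 (dehydration). The sulfamate ester of this very electron-rich benzylic alcohol may ionise, after which the cation could be captured by the ring alkene or lose geometric control. The fallback sets out from ketone 24 and comes back at 26, avoiding the alcohol. KN(SiMe3)2 and PhNTf2 (THF, −78 °C) would convert 24, through its Z(O)-enolate, into (1Z)-1-(5,7-dimethoxy-2-oxo-2H-chromen-8-yl)-2-[(1S,2R)-2-(5,7-dimethoxy-2-oxo-2H-chromen-8-yl)-1,4-dimethylcyclohex-3-en-1-yl]ethenyl trifluoromethanesulfonate F10. Palladium-catalysed formate reduction (Pd(OAc)2, PPh3, n-Bu3N, HCO2H, DMF, 60 °C) would replace the triflate by hydrogen with retention of alkene geometry and give 26.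

**Further compounds**

F1 | step 11 | 1,3-dimethoxy-5-(methoxymethoxy)benzene | COCOc1cc(OC)cc(OC)c1
F2 | step 11 | 8-[(1R,6R)-6-{2-[2,4-dimethoxy-6-(methoxymethoxy)phenyl]-2-hydroxyethyl}-3,6-dimethylcyclohex-2-en-1-yl]-5,7-dimethoxy-2H-chromen-2-one (carbinol epimers) | COCOc1cc(OC)cc(OC)c1C(O)C[C@@]1(C)CCC(C)=C[C@H]1c1c(OC)cc(OC)c2ccc(=O)oc12
F3 | step 11 | 8-[(1R,6R)-6-{2-[2,4-dimethoxy-6-(methoxymethoxy)phenyl]-2-oxoethyl}-3,6-dimethylcyclohex-2-en-1-yl]-5,7-dimethoxy-2H-chromen-2-one | COCOc1cc(OC)cc(OC)c1C(=O)C[C@@]1(C)CCC(C)=C[C@H]1c1c(OC)cc(OC)c2ccc(=O)oc12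
F4 | step 4 | 5,7-dimethoxy-2-oxo-2H-chromene-8-carbaldehyde | COc1cc(OC)c2ccc(=O)oc2c1C=O
F5 | step 4 | 8-(1-hydroxyprop-2-en-1-yl)-5,7-dimethoxy-2H-chromen-2-one (racemic) | COc1cc(OC)c2ccc(=O)oc2c1C(O)C=C
F6 | step 4 | N-cyclohexyl-5-methylhex-5-en-1-imine | CC(=C)CCCC=NC1CCCCC1
F7 | step 4 | 5-methylhex-5-enal | CC(=C)CCCC=O
F8 | step 4 | (3R)-3-(5,7-dimethoxy-2-oxo-2H-chromen-8-yl)-2-(3-methylbut-3-en-1-yl)pent-4-enal (either C2 epimer) | O=CC(CCC(C)=C)[C@@H](C=C)c1c(OC)cc(OC)c2ccc(=O)oc12
F9 | step 4 | (2R)-2-(5,7-dimethoxy-2-oxo-2H-chromen-8-yl)-4-methylcyclohex-3-ene-1-carbaldehyde (either C1 epimer) | O=CC1CCC(C)=C[C@H]1c1c(OC)cc(OC)c2ccc(=O)oc12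
F10 | step 15 | (1Z)-1-(5,7-dimethoxy-2-oxo-2H-chromen-8-yl)-2-[(1S,2R)-2-(5,7-dimethoxy-2-oxo-2H-chromen-8-yl)-1,4-dimethylcyclohex-3-en-1-yl]ethenyl trifluoromethanesulfonate | COc1cc(OC)c2ccc(=O)oc2c1/C(OS(=O)(=O)C(F)(F)F)=C/[C@@]1(C)CCC(C)=C[C@H]1c1c(OC)cc(OC)c2ccc(=O)oc12
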